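(The numbers in the tables stem from a simulated flask with constants of no real substance, and the scatter is random.)

**The count.** The number that mattered for the flask with 34 mM of substrate was how many target half-lives fit into its 2.0 d. In Wednesday's run target, as a fraction of the charge, fell from 21.4% to 8.7% between 10.0 h and 20.0 h, a half-life, as read, of 7.70 h, so the count was 6.23: the time asked, measured in half-lives of target. Monday's run, with 75 mM, gave 7.33 h, so I carried the half-life over to the new charge.

| flask | substrate | remark | time |
|---|---|---|---|
| Wednesday's | 48 mM | run made earlier |  |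
| Monday's | 75 mM | run made earlier |  |
| flask | 34 mM |  | 2.0 d |

| run | time / h | target / % | isomer of the product A / % | substrate / % |
|---|---|---|---|---|
| Wednesday's | 10.0 | 21.4 | 25.4 | 6.7 |
| Wednesday's | 20.0 | 8.7 | 30.4 | 4.1 |
| Wednesday's | 30.0 | 4.6 | 31.8 | 1.2 |
| Wednesday's | 40.0 | 2.4 | 32.6 | 1.3 |
| Monday's | 5.00 | 30.9 | 19.6 | 12.3 |
| Monday's | 15.0 | 12.0 | 26.8 | 3.2 |
| Monday's | 25.0 | 5.4 | 29.1 | 1.7 |
| Monday's | 40.0 | 3.0 | 30.1 | 1.3 |

(scatter of a reading: 0.5 percentage points)

1. ratio of target to isomer of the product A at 3.0 min
2. ratio of target to isomer of the product A at 1.5 h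
3. ratio of target to isomer of the product A at 2.0 d
4. which of target and isomer of the product A there is more of at 2.0 d

- the numbers in the tables scatter by 0.5 percentage points (one standard deviation)

**Reading it.** At 3.0 min and 1.5 h the count was 0.00649 and 0.195, so I expected the two early ratios to lie close together. The time 2.0 d is far longer than the half-life, and isomer of the product A held at 32.6% after 40.0 h on Wednesday, far above target, so I gave isomer of the product A the lead. Target ahead early and isomer of the product A ahead late looked like kinetic against thermodynamic control.

**The test.** Halving took Monday's target from 5.4% at 25.0 h to 1.40% at 40.0 h, but the reading was 3.0%, with a scatter of 0.5 percentage points. So the count gave the direction but not the end: the reading stood above the halving. I committed to the late ratios as read, 0.0736 on Wednesday and 0.0997 on Monday.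

**The forecast.** It gave 1.9, 1.8 and 0.055, with isomer of the product A ahead, holding that “Target then decays roughly first order”. Its last ratio lies below mine.

**The flask.** The ratios came out at 3.08, 2.60 and 0.0806, with isomer of the product A ahead.

    substrate ⇌ target (K = 3.10, k = 9.90 × 10⁻⁵ s⁻¹)
    substrate ⇌ isomer of the product A (K = 71.0, k = 3.20 × 10⁻⁵ s⁻¹)
    target ⇌ isomer of the product B (K = 17.0, k = 2.70 × 10⁻⁵ s⁻¹)
    2 substrate → homo dimer (k = 5.80 × 10⁻⁴ M⁻¹ s⁻¹)

**The count again.** In this flask at 2.0 d target stood at 2.83% against 35.1% of isomer of the product A, and target stood at 2.21% after 20.0 d. Of the 6.23 half-lives, 2.49 lay between 0.200 d and 1.00 d, which takes this flask's target from 35.7% to 6.33%; it stood at 7.04%.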